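## The problem

Amaurone B joins a fully substituted cyclohexane to a 2-methoxy-3,5-dimethyl-4-pyranone through a six-carbon (E,E,E)-triene, C1′ to C6′, with methyl groups at C2′ and C6′. The ring is numbered C1 (CH carrying the triene), C2 (CHMe), C3 (C(Me)OH), C4 (CHOAc), C5 (C(Me)OH), C6 (CHOAc); the same locants are used for acyclic intermediates. All six ring carbons are stereocentres and two are quaternary carbinols. The four oxygens lie on one face (called α here) and the four carbon substituents (the C1 chain and the methyls at C2, C3 and C5) on the other (β).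

The C2/C3 pair can be fixed in open-chain form by a stereospecific epoxide opening. C3 can then steer C4 and C5 if it is locked into a small ring. C2 to C5 together can dictate C1 and C6 in a chair-like ring closure.

Several groups are fragile. The acetates sit next to cis tertiary hydroxyls and can migrate or be cleaved by base. C1–H is allylic and vinylogously acidic with a β-acetoxy group at C6. The triene is sensitive to light and strong acid, and the α-methoxy-γ-pyranone to hard nucleophiles.

The feature that opens the structure is the C6 carbinol next to C1, with O and C trans, and the trisubstituted (E)-C1′=C2′ alkene one bond away from C1. This homoallylic alcohol is the product pattern of a carbonyl-ene reaction. Moving the alkene back to C1=C1′ and breaking C1–C6 gives an acyclic 6-alkenal whose C2′–H is the hydrogen that migrates.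

## Retrosynthesis

**Pyranone junction.** The C5′=C6′ bond of target 34 is cut last-in-first-out by a Horner–Wadsworth–Emmons disconnection into dienal 24 and phosphonate 32. Cutting here rather than at C3′=C4′ leaves the finished, correctly acetylated ring on one fragment and the pyranone on the other, so the last step is a union of two complete halves and the triene never sees acid. The forward reaction must give the (E)-trisubstituted alkene and must not disturb two acetates. Phosphonate 32 goes back through bromide 31 and ethylpyranone 29 to the acyclic triketo ester 27 and ethyl 2-methyl-3-oxopentanoate 25.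

**Dienal to ring.** Dienal 24 is simplified by removing the two acetates (tetraol 23), then the two-carbon unit C4′–C5′ and the free hydroxyls (dioxolane 22, enal 21, triol 20). This reaches the protected cyclohexanol 19. Only chemoselective operations are asked: MnO2 on an allylic alcohol, a Wittig homologation, one acid hydrolysis, and acetylation of secondary but not tertiary hydroxyls.

**Key disconnection.** In 19 the C1–C6 bond is cut and the C1′=C2′ alkene is moved to C1=C1′, giving aldehyde 18. This removes the ring and two stereocentres and leaves an open chain whose four stereocentres are all of the 1,2-related, individually addressable kind. A cut at C3–C4 or C4–C5 (aldol or pinacol type) would have to form a bond between two hindered oxygenated carbons with no comparable stereochemical model. The weak point is the 1,2-disubstituted alkene, a modest ene donor, and the design answers it from within in four ways: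
- O4 and O5 are tied in a cis-dioxolane, which holds the aldehyde carbon and the alkene arm on the same side of a five-membered ring.
- The C3 oxygen is a tertiary silyl ether, so no lactol can form.
- The aldehyde is α-alkoxy and can be chelated.
- The C2′ centre is (R), so the suprafacial hydrogen transfer that gives the (E)-alkene is also the sterically easier one.

**Aldehyde to lactone.** Aldehyde 18 comes from diol 16 by silylation (17) and oxidative desilylation. The (E)-alkene of 16 comes from the alkyne of 15, and the 1,4-diol 15 from hydride reduction of lactone 14. Seeing C6 and O3 as a γ-lactone is the central simplification. The alkyne is kept as a masked alkene until after the osmylation, where an alkene in the chain would compete.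

**The C4/C5 diol.** Acetonide 14 goes back to diol 13 and this to butenolide 12 by removal of the two cis hydroxyls. The obvious neighbour, adding a C5–C6 nucleophile to a C4 aldehyde, was rejected: chelation control there gives the C3/C4 threo relationship, the opposite of what the ring needs. In the butenolide, O3 is held in the plane of the C4=C5 alkene and the two faces differ only by the C3 substituents (methyl against the branched chain). Attack on the methyl face gives exactly the all-α arrangement of O3, O4 and O5. The forward step must discriminate these faces and leave the alkyne alone.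

**Butenolide to diol.** Butenolide 12 is opened to the (Z)-hydroxy enoate 11 and cut at C4=C5 to the α-hydroxy aldehyde 10, and 10 is the oxidised form of 1,2-diol 9. The forward reaction must be a (Z)-selective olefination of a hindered aldehyde that cannot epimerise.

**The C2/C3 pair.** Diol 9 is cut at C1–C2 into alkyne 4 and epoxy alcohol 6. One asymmetric epoxidation of (E)-2-methylbut-2-en-1-ol 5 sets C3, and an SN2 opening with inversion sets C2. Alkyne 4 comes in two steps from methyl (S)-3-hydroxy-2-methylpropanoate 1 through silyl ether 2 and aldehyde 3.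

## Roads not taken

**Alternative 1:** The C3–O and C6–O bonds are cut. The cis-disubstituted cyclohexa-1,3-diene A1 would take up singlet oxygen (O2, visible light, tetraphenylporphyrin) across C3 and C6 on the face away from the C1 and C2 substituents, giving endoperoxide A2. O–O reduction would then give the cis-1,4-diol.
- Merits: two C–O bonds and their cis relationship in one step from air, no protecting groups, and a direct lead into the osmylation of alternative 3. For installing ring oxygen it is clearly shorter than the chosen plan, which spends many steps on the same four oxygens.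
- Weak points: A1 has to be made enantiopure first, and nothing in this step helps with that. The diene carries several allylic hydrogens, so the ene mode of singlet oxygen competes with the [4+2] mode. A2 has a C6–H and can rearrange to a hydroxy enone with base (Kornblum–DeLaMare). C1 carries only a one-carbon handle, so the triene must be grown from a C1 aldehyde that can epimerise away from the cis C1/C2 arrangement.
- Comparison: the chosen plan has absolute control from one catalytic asymmetric epoxidation. The C1 side-chain alkene is created in the ring closure itself, so no epimerisable C1 carbonyl ever exists. It needs no photochemistry or peroxide handling.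

**Alternative 2:** The C1–C6 and C2–C3 bonds are cut in a Diels–Alder sense. The 1-methoxy-3-silyloxy diene A4 would add to menthyloxybutenolide A3 on the face opposite the menthyloxy group, and acid work-up would give the cis-fused cyclohexenone lactone A5.
- Merits: two ring bonds, the ring, the cis C1/C2 relationship and the absolute configuration arise in one step from cheap materials, with a recoverable auxiliary. In ring construction this is far more economical than the twelve-step open-chain build-up used here.
- Weak points: after the cycloaddition only the C4 oxygen is present. C3 must be hydroxylated to a quaternary carbinol, the enone turned into the C5/C6 diol, the acetal carbon reduced to the C2 methyl and the lactone carbonyl turned into the side chain. The terminally substituted diene is also a sluggish partner with regiochemical and endo/exo questions at C3.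
- Comparison: in the chosen plan every ring stereocentre and every ring oxygen is already in place when the ring closes, and what follows is chain extension and acetylation only.

**Alternative 3:** The C4–O and C5–O bonds are cut. OsO4·TMEDA, hydrogen-bonded to the C3 and C6 hydroxyls of cyclohexenediol A6, would add to the C4=C5 alkene on their face and give the all-cis tetraol A7.
- Merits: two directing hydroxyls on the same face make the facial outcome very secure. In this respect it is better than the purely steric osmylation of step 7 of the chosen plan.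
- Weak points: no ring or carbon–carbon bond is made, the osmium is stoichiometric, and the step presupposes A6, which is the reduction product of A2 and so inherits the problems of alternative 1.
- Comparison: the chosen plan does its osmylation early, on a small butenolide where a minor diastereomer can be removed cheaply, and its key step builds the carbocycle and the first triene alkene together.

Key step: step 13

## Route

Step 1
Reactants: 1 methyl (S)-3-hydroxy-2-methylpropanoate
Product: 2 methyl (S)-3-[(tert-butyldimethylsilyl)oxy]-2-methylpropanoate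
Conditions: TBSCl, imidazole, CH2Cl2, 0 °C to rt
Reagents that add atoms: tert-butyl(chloro)dimethylsilane, CC(C)(C)[Si](C)(C)Cl
Why: Routine silylation of a primary alcohol; the stereocentre is not touched.

Step 2
Reactants: 2 methyl (S)-3-[(tert-butyldimethylsilyl)oxy]-2-methylpropanoate
Product: 4 (R)-tert-butyldimethyl[(2-methylbut-3-yn-1-yl)oxy]silane, via aldehyde 3 (not isolated)
Conditions: i-Bu2AlH, CH2Cl2, −78 °C; then MeOH, K2CO3, dimethyl (1-diazo-2-oxopropyl)phosphonate, −78 °C to rt
Reagents that add atoms: dimethyl (1-diazo-2-oxopropyl)phosphonate, COP(=O)(OC)C(=[N+]=[N-])C(C)=O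
Why: Partial reduction of the ester followed in the same flask by Ohira–Bestmann (Seyferth–Gilbert) homologation of aldehyde 3 to the terminal alkyne. The α-centre keeps its arrangement in space (the descriptor changes from S to R only because the priorities change), and keeping 3 cold and unisolated limits epimerisation.

Step 3
Reactants: 5 (E)-2-methylbut-2-en-1-ol
Product: 6 [(2S,3S)-2,3-dimethyloxiran-2-yl]methanol
Conditions: Ti(OiPr)4 (cat.), L-(+)-diethyl tartrate (cat.), t-BuOOH, 4 Å molecular sieves, CH2Cl2, −20 °C
Reagents that add atoms: tert-butyl hydroperoxide, CC(C)(C)OO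
Why: Sharpless asymmetric epoxidation of a trisubstituted (E)-allylic alcohol; the L-(+)-tartrate catalyst delivers oxygen to the face that gives the (2S,3S)-epoxide. This fixes the future C3 directly and the future C2 after inversion.

Step 4
Reactants: 4 (R)-tert-butyldimethyl[(2-methylbut-3-yn-1-yl)oxy]silane; 6 [(2S,3S)-2,3-dimethyloxiran-2-yl]methanol
Product: 9 (2R,3S,6R)-7-[(tert-butyldimethylsilyl)oxy]-2,3,6-trimethylhept-4-yne-1,2-diol, via lithium acetylide 7 (not isolated), via alkynylalane 8 (not isolated)
Conditions: 4 (3 equiv), n-BuLi, toluene, 0 °C; Et2AlCl, 0 °C; then 6, 0 °C to rt; aq. potassium sodium tartrate (KNaC4H4O6)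
Reagents that add atoms: none
Why: Hydroxyl-assisted opening of a 2,3-epoxy alcohol by a diethylalkynylalane. The aluminium alkoxide activates the oxirane and the alkynyl group enters by SN2 with inversion at the CHMe carbon remote from the carbinol, the quaternary carbon being closed to substitution. This forms C1–C2 and sets C2 relative to C3; excess 4 is recovered.

Step 5
Reactants: 9 (2R,3S,6R)-7-[(tert-butyldimethylsilyl)oxy]-2,3,6-trimethylhept-4-yne-1,2-diol
Product: 10 (2R,3S,6R)-7-[(tert-butyldimethylsilyl)oxy]-2-hydroxy-2,3,6-trimethylhept-4-ynal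
Conditions: SO3·pyridine, DMSO, i-Pr2NEt, CH2Cl2, 0 °C
Reagents that add atoms: none
Why: Parikh–Doering oxidation takes only the primary alcohol of the 1,2-diol to the aldehyde without glycol cleavage. The tertiary hydroxyl cannot be oxidised and the α-carbon is quaternary, so nothing can epimerise.

Step 6
Reactants: 10 (2R,3S,6R)-7-[(tert-butyldimethylsilyl)oxy]-2-hydroxy-2,3,6-trimethylhept-4-ynal
Product: 12 (5S)-5-[(2S,5R)-6-[(tert-butyldimethylsilyl)oxy]-5-methylhex-3-yn-2-yl]-3,5-dimethylfuran-2(5H)-one, via (Z)-hydroxy enoate 11 (not isolated)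
Conditions: ethyl 2-[bis(2,2,2-trifluoroethoxy)phosphoryl]propanoate, KN(SiMe3)2, 18-crown-6, THF, −78 °C to rt; then PPTS (cat.), CH2Cl2, rt
Reagents that add atoms: ethyl 2-[bis(2,2,2-trifluoroethoxy)phosphoryl]propanoate, CCOC(=O)C(C)P(=O)(OCC(F)(F)F)OCC(F)(F)F
Why: Still–Gennari variant of the Horner–Wadsworth–Emmons reaction gives the (Z)-trisubstituted enoate 11. Its cis tertiary hydroxyl then closes onto the ester (5-exo-trig acyl substitution) to the butenolide, which ties O3 to C6 and holds C4=C5 in a flat five-membered template.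

Step 7
Reactants: 12 (5S)-5-[(2S,5R)-6-[(tert-butyldimethylsilyl)oxy]-5-methylhex-3-yn-2-yl]-3,5-dimethylfuran-2(5H)-one
Product: 13 (3R,4S,5R)-5-[(2S,5R)-6-[(tert-butyldimethylsilyl)oxy]-5-methylhex-3-yn-2-yl]-3,4-dihydroxy-3,5-dimethyloxolan-2-one
Conditions: OsO4 (5 mol %), N-methylmorpholine N-oxide, MeSO2NH2, acetone/H2O, rt
Reagents that add atoms: N-methylmorpholine N-oxide, C[N+]1([O-])CCOCC1; water, O (both oxygens are passed on by the OsO4 catalyst, O=[Os](=O)(=O)=O)
Why: Catalytic syn-dihydroxylation of the butenolide alkene. The reagent should come in on the face that carries the small methyl group at the quaternary C3, away from the branched chain, which puts O4 and O5 cis to each other and on the same side as O3 in the later ring. Internal alkynes are essentially inert to catalytic OsO4 at room temperature.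

Step 8
Reactants: 13 (3R,4S,5R)-5-[(2S,5R)-6-[(tert-butyldimethylsilyl)oxy]-5-methylhex-3-yn-2-yl]-3,4-dihydroxy-3,5-dimethyloxolan-2-one
Product: 14 3,4-O-isopropylidene acetal (acetonide) of 13
Conditions: 2-methoxypropene, PPTS (cat.), CH2Cl2, 0 °C to rt
Reagents that add atoms: 2-methoxypropene, COC(C)=C
Why: Acid-catalysed acetalisation; a cis-diol on a five-membered lactone closes readily to the cis-fused dioxolane, which masks O4 and O5 until step 17.

Step 9
Reactants: 14 3,4-O-isopropylidene acetal (acetonide) of 13
Product: 15 (2R,3S,6R)-7-[(tert-butyldimethylsilyl)oxy]-2-[(4R,5S)-5-(hydroxymethyl)-2,2,5-trimethyl-1,3-dioxolan-4-yl]-3,6-dimethylhept-4-yn-2-ol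
Conditions: LiBH4, THF, 0 °C to rt
Reagents that add atoms: none
Why: Hydride reduction of the lactone to the 1,4-diol frees C6 as a primary alcohol and O3 as a tertiary alcohol; silyl ether, acetonide and alkyne are inert.

Step 10
Reactants: 15 (2R,3S,6R)-7-[(tert-butyldimethylsilyl)oxy]-2-[(4R,5S)-5-(hydroxymethyl)-2,2,5-trimethyl-1,3-dioxolan-4-yl]-3,6-dimethylhept-4-yn-2-ol
Product: 16 (2R,3S,4E,6R)-7-[(tert-butyldimethylsilyl)oxy]-2-[(4R,5S)-5-(hydroxymethyl)-2,2,5-trimethyl-1,3-dioxolan-4-yl]-3,6-dimethylhept-4-en-2-ol
Conditions: Na, NH3 (l), THF, t-BuOH, −78 to −33 °C; NH4Cl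
Reagents that add atoms: none
Why: Dissolving-metal reduction of the internal alkyne goes through a vinyl radical anion that takes up the trans geometry, giving the (E)-alkene. It is placed after the osmylation so no alkene competes there, and the two propargylic stereocentres carry no leaving group.

Step 11
Reactants: 16 (2R,3S,4E,6R)-7-[(tert-butyldimethylsilyl)oxy]-2-[(4R,5S)-5-(hydroxymethyl)-2,2,5-trimethyl-1,3-dioxolan-4-yl]-3,6-dimethylhept-4-en-2-ol
Product: 17 bis(triethylsilyl) ether of 16 (primary C6–O and tertiary C3–O both silylated)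
Conditions: TESOTf, 2,6-lutidine, CH2Cl2, −78 to 0 °C
Reagents that add atoms: triethylsilyl trifluoromethanesulfonate, CC[Si](CC)(CC)OS(=O)(=O)C(F)(F)F
Why: The silyl triflate silylates the primary and the hindered tertiary hydroxyl alike; the tertiary ether is needed so that the coming C6 aldehyde cannot close to a lactol on O3.

Step 12
Reactants: 17 bis(triethylsilyl) ether of 16
Product: 18 (4R,5S)-5-[(2R,3S,4E,6R)-7-[(tert-butyldimethylsilyl)oxy]-3,6-dimethyl-2-[(triethylsilyl)oxy]hept-4-en-2-yl]-2,2,4-trimethyl-1,3-dioxolane-4-carbaldehyde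
Conditions: (COCl)2, DMSO, CH2Cl2, −78 to −30 °C; Et3N, to 0 °C
Reagents that add atoms: none
Why: Under Swern conditions a primary triethylsilyl ether is cleaved and oxidised straight to the aldehyde, while the tertiary TES ether and the primary TBS ether stay (a known selective oxidative desilylation). The aldehyde sits on a quaternary carbon and cannot epimerise.

Step 13
Reactants: 18 (4R,5S)-5-[(2R,3S,4E,6R)-7-[(tert-butyldimethylsilyl)oxy]-3,6-dimethyl-2-[(triethylsilyl)oxy]hept-4-en-2-yl]-2,2,4-trimethyl-1,3-dioxolane-4-carbaldehyde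
Product: 19 1β-[(E)-3-[(tert-butyldimethylsilyl)oxy]-2-methylprop-1-en-1-yl]-4α,5α-(isopropylidenedioxy)-2β,3β,5β-trimethyl-3α-[(triethylsilyl)oxy]cyclohexan-6α-ol
Conditions: Me2AlCl (2.5 equiv), CH2Cl2, −78 to −20 °C; aq. potassium sodium tartrate (KNaC4H4O6)
Reagents that add atoms: none
Why: Me2AlCl binds the C6 aldehyde, chelated to the neighbouring dioxolane oxygen on C5, and the C1=C1′ alkene attacks C6 through C1 while the C2′ hydrogen passes to the carbonyl oxygen in a concerted but asynchronous carbonyl-ene reaction; the methyl groups on aluminium take up any stray proton. The closest known reaction type is the Lewis-acid cyclisation of 6-alkenals to trans-2-alkenylcyclohexanols (citronellal to isopulegol), here with a less nucleophilic 1,2-disubstituted alkene. The cyclohexane closes 6-exo-trig at the carbonyl carbon and the new double bond ends up exocyclic. Both new centres are set in the chair that has C2-Me, O3 and O5 axial, the other chair being ruled out by a 1,3-diaxial clash of the C3 and C5 methyls. At C6 the oxygen takes the equatorial site because the axial one is syn-axial to the C2 methyl. At C1 the alkenyl arm must be equatorial because an axial arm would meet both axial oxygens, so O6 and the side chain come out trans. The (E) geometry of C1′=C2′ follows from suprafacial hydrogen transfer: with the (E)-alkene and the (R) centre at C2′ the hydrogen reaches the oxygen only in the rotamer that turns the methyl towards C1 and the CH2OTBS group outwards. The needed selectivities (C1/C6 trans, E) and the reactivity of a weak ene donor are secured by the substrate: the cis-dioxolane holds both reacting arms on one side of a five-membered ring, two quaternary carbons restrict the tether, and the chelated α-alkoxy aldehyde is a strongly activated enophile.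

Step 14
Reactants: 19 1β-[(E)-3-[(tert-butyldimethylsilyl)oxy]-2-methylprop-1-en-1-yl]-4α,5α-(isopropylidenedioxy)-2β,3β,5β-trimethyl-3α-[(triethylsilyl)oxy]cyclohexan-6α-ol
Product: 20 1β-[(E)-3-hydroxy-2-methylprop-1-en-1-yl]-4α,5α-(isopropylidenedioxy)-2β,3β,5β-trimethylcyclohexane-3α,6α-diol
Conditions: HF·pyridine (excess), pyridine, THF, 0 °C to rt
Reagents that add atoms: none
Why: Fluoride cleaves both silyl ethers (Si–F bond formation) while the acetonide survives the pyridine-buffered medium; a free tertiary C3–OH is harmless in what follows.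

Step 15
Reactants: 20 1β-[(E)-3-hydroxy-2-methylprop-1-en-1-yl]-4α,5α-(isopropylidenedioxy)-2β,3β,5β-trimethylcyclohexane-3α,6α-diol
Product: 21 (E)-3-[3α,6α-dihydroxy-4α,5α-(isopropylidenedioxy)-2β,3β,5β-trimethylcyclohex-1β-yl]-2-methylprop-2-enal
Conditions: MnO2, CH2Cl2, rt
Reagents that add atoms: none
Why: MnO2 oxidises only the allylic primary alcohol; the saturated secondary and tertiary hydroxyls are inert and no free 1,2-diol is present that could be cleaved.

Step 16
Reactants: 21 (E)-3-[3α,6α-dihydroxy-4α,5α-(isopropylidenedioxy)-2β,3β,5β-trimethylcyclohex-1β-yl]-2-methylprop-2-enal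
Product: 22 2-[(3E)-4-[3α,6α-dihydroxy-4α,5α-(isopropylidenedioxy)-2β,3β,5β-trimethylcyclohex-1β-yl]-3-methylbuta-1,3-dien-1-yl]-1,3-dioxolane (E/Z mixture at the new C3′=C4′ bond)
Conditions: [(1,3-dioxolan-2-yl)methyl]triphenylphosphonium bromide, KOt-Bu, THF, 0 °C; then 21, 0 °C to rt
Reagents that add atoms: [(1,3-dioxolan-2-yl)methyl]triphenylphosphonium bromide, [Br-].C(C1OCCO1)[P+](c1ccccc1)(c1ccccc1)c1ccccc1
Why: Wittig reaction with the ylide of a protected acetaldehyde unit adds C4′ and C5′ in one operation. Because the product is an acetal, not an aldehyde, it cannot be homologated a second time, which a formyl ylide would risk; the ylide is preformed without excess alkoxide so the hydroxyls stay un-ionised.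

Step 17
Reactants: 22 2-[(3E)-4-[3α,6α-dihydroxy-4α,5α-(isopropylidenedioxy)-2β,3β,5β-trimethylcyclohex-1β-yl]-3-methylbuta-1,3-dien-1-yl]-1,3-dioxolane
Product: 23 (2E,4E)-4-methyl-5-(3α,4α,5α,6α-tetrahydroxy-2β,3β,5β-trimethylcyclohex-1β-yl)penta-2,4-dienal
Conditions: 2 M aq. HCl, THF, rt
Reagents that add atoms: water, O
Why: Aqueous acid hydrolyses the dienyl dioxolane and the acetonide in one operation, and the conjugated dienal should settle into the (2E,4E) form under these equilibrating conditions. Acid is used here, before the pyranone triene exists.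

Step 18
Reactants: 23 (2E,4E)-4-methyl-5-(3α,4α,5α,6α-tetrahydroxy-2β,3β,5β-trimethylcyclohex-1β-yl)penta-2,4-dienal
Product: 24 (2E,4E)-5-(4α,6α-diacetoxy-3α,5α-dihydroxy-2β,3β,5β-trimethylcyclohex-1β-yl)-4-methylpenta-2,4-dienal
Conditions: Ac2O, pyridine, DMAP (cat.), CH2Cl2, 0 °C to rt
Reagents that add atoms: acetic anhydride, CC(=O)OC(C)=O
Why: DMAP-catalysed acylation of the two secondary hydroxyls at C4 and C6; the tertiary hydroxyls at C3 and C5 are too hindered to react at room temperature.

Step 19
Reactants: 25 ethyl 2-methyl-3-oxopentanoate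
Product: 27 ethyl 2,4-dimethyl-3,5-dioxoheptanoate, via dianion 26 (not isolated)
Conditions: NaH, THF, 0 °C; n-BuLi, 0 °C; then N-methoxy-N-methylpropanamide, 0 °C to rt; aq. HCl
Reagents that add atoms: N-methoxy-N-methylpropanamide, CCC(=O)N(C)OC
Why: Stepwise deprotonation at C2 and then C4 gives the β-keto ester dianion, which is acylated at its more reactive terminal carbon (Claisen-type γ-acylation).

Step 20
Reactants: 27 ethyl 2,4-dimethyl-3,5-dioxoheptanoate
Product: 28 6-ethyl-4-hydroxy-3,5-dimethyl-2H-pyran-2-one
Conditions: DBU, toluene, reflux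
Reagents that add atoms: none
Why: Base-mediated lactonisation of the enolised 5-keto group onto the ester gives the 4-hydroxy-2-pyranone with loss of ethanol.

Step 21
Reactants: 28 6-ethyl-4-hydroxy-3,5-dimethyl-2H-pyran-2-one
Product: 29 2-ethyl-6-methoxy-3,5-dimethyl-4H-pyran-4-one
Conditions: MeOTf, CH2Cl2, rt; aq. NaHCO3
Reagents that add atoms: methyl trifluoromethanesulfonate, COS(=O)(=O)C(F)(F)F
Why: A hard methylating agent alkylates the ring carbonyl oxygen of a 4-hydroxy-2-pyranone, and deprotonation of the resulting hydroxypyrylium salt gives the 2-methoxy-4-pyranone (O-alkylation with a known regiochemical preference in this class). Any 4-methoxy-2-pyranone isomer is removed by chromatography.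

Step 22
Reactants: 29 2-ethyl-6-methoxy-3,5-dimethyl-4H-pyran-4-one
Product: 31 2-(1-bromoethyl)-6-methoxy-3,5-dimethyl-4H-pyran-4-one (racemic), via lithium dienolate 30 (not isolated)
Conditions: LiN(SiMe3)2, THF, −78 °C; then added to N-bromosuccinimide, THF, −78 °C
Reagents that add atoms: N-bromosuccinimide, BrN1C(=O)CCC1=O
Why: The CH2 of the 2-ethyl group is vinylogously α to the pyranone carbonyl and is the only acidic position; the extended enolate is brominated at carbon (enolate α-halogenation), and inverse addition limits double bromination.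

Step 23
Reactants: 31 2-(1-bromoethyl)-6-methoxy-3,5-dimethyl-4H-pyran-4-one
Product: 32 diethyl [1-(6-methoxy-3,5-dimethyl-4-oxo-4H-pyran-2-yl)ethyl]phosphonate (racemic)
Conditions: P(OEt)3, neat, 130 °C
Reagents that add atoms: triethyl phosphite, CCOP(OCC)OCC
Why: Michaelis–Arbuzov reaction of an activated secondary bromide.

Step 24
Reactants: 24 (2E,4E)-5-(4α,6α-diacetoxy-3α,5α-dihydroxy-2β,3β,5β-trimethylcyclohex-1β-yl)-4-methylpenta-2,4-dienal; 32 diethyl [1-(6-methoxy-3,5-dimethyl-4-oxo-4H-pyran-2-yl)ethyl]phosphonate
Product: 34 Amaurone B, via lithiated phosphonate 33 (not isolated)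
Conditions: 32 (1.5 equiv), LiN(SiMe3)2 (1.4 equiv), THF, −78 °C; then 24, −78 to 0 °C, exclusion of light
Reagents that add atoms: none
Why: Horner–Wadsworth–Emmons olefination. The pyranone-stabilised anion adds reversibly, so the trisubstituted C5′=C6′ bond should form under thermodynamic control with the pyranone trans to the chain (E). The anion is kept in slight excess over the base and is too weak a base to ionise the tertiary alcohols or attack the acetates.

## Compound list

1 | methyl (S)-3-hydroxy-2-methylpropanoate | COC(=O)[C@@H](C)CO | starting material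
2 | methyl (S)-3-[(tert-butyldimethylsilyl)oxy]-2-methylpropanoate | COC(=O)[C@@H](C)CO[Si](C)(C)C(C)(C)C | intermediate
3 | (S)-3-[(tert-butyldimethylsilyl)oxy]-2-methylpropanal | O=C[C@@H](C)CO[Si](C)(C)C(C)(C)C | intermediate
4 | (R)-tert-butyldimethyl[(2-methylbut-3-yn-1-yl)oxy]silane | C#C[C@@H](C)CO[Si](C)(C)C(C)(C)C | intermediate
5 | (E)-2-methylbut-2-en-1-ol | C/C=C(\C)CO | starting material
6 | [(2S,3S)-2,3-dimethyloxiran-2-yl]methanol | OC[C@]1(C)O[C@H]1C | intermediate
7 | [(3R)-4-[(tert-butyldimethylsilyl)oxy]-3-methylbut-1-yn-1-yl]lithium | [Li]C#C[C@@H](C)CO[Si](C)(C)C(C)(C)C | intermediate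
8 | [(3R)-4-[(tert-butyldimethylsilyl)oxy]-3-methylbut-1-yn-1-yl]diethylaluminium | CC[Al](CC)C#C[C@@H](C)CO[Si](C)(C)C(C)(C)C | intermediate
9 | (2R,3S,6R)-7-[(tert-butyldimethylsilyl)oxy]-2,3,6-trimethylhept-4-yne-1,2-diol | CC(C)(C)[Si](C)(C)OC[C@H](C)C#C[C@H](C)[C@@](C)(O)CO | intermediate
10 | (2R,3S,6R)-7-[(tert-butyldimethylsilyl)oxy]-2-hydroxy-2,3,6-trimethylhept-4-ynal | CC(C)(C)[Si](C)(C)OC[C@H](C)C#C[C@H](C)[C@@](C)(O)C=O | intermediate
11 | ethyl (2Z,4S,5S,8R)-9-[(tert-butyldimethylsilyl)oxy]-4-hydroxy-2,4,5,8-tetramethylnon-2-en-6-ynoate | CC(C)(C)[Si](C)(C)OC[C@H](C)C#C[C@H](C)[C@@](C)(O)/C=C(/C)C(=O)OCC | intermediate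
12 | (5S)-5-[(2S,5R)-6-[(tert-butyldimethylsilyl)oxy]-5-methylhex-3-yn-2-yl]-3,5-dimethylfuran-2(5H)-one | CC(C)(C)[Si](C)(C)OC[C@H](C)C#C[C@H](C)[C@@]1(C)OC(=O)C(C)=C1 | intermediate
13 | (3R,4S,5R)-5-[(2S,5R)-6-[(tert-butyldimethylsilyl)oxy]-5-methylhex-3-yn-2-yl]-3,4-dihydroxy-3,5-dimethyloxolan-2-one | CC(C)(C)[Si](C)(C)OC[C@H](C)C#C[C@H](C)[C@@]1(C)OC(=O)[C@](C)(O)[C@@H]1O | intermediate
14 | 3,4-O-isopropylidene acetal (acetonide) of 13 | CC(C)(C)[Si](C)(C)OC[C@H](C)C#C[C@H](C)[C@@]1(C)OC(=O)[C@]2(C)OC(C)(C)O[C@H]12 | intermediate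
15 | (2R,3S,6R)-7-[(tert-butyldimethylsilyl)oxy]-2-[(4R,5S)-5-(hydroxymethyl)-2,2,5-trimethyl-1,3-dioxolan-4-yl]-3,6-dimethylhept-4-yn-2-ol | CC(C)(C)[Si](C)(C)OC[C@H](C)C#C[C@H](C)[C@@](C)(O)[C@H]1OC(C)(C)O[C@@]1(C)CO | intermediate
16 | (2R,3S,4E,6R)-7-[(tert-butyldimethylsilyl)oxy]-2-[(4R,5S)-5-(hydroxymethyl)-2,2,5-trimethyl-1,3-dioxolan-4-yl]-3,6-dimethylhept-4-en-2-ol | CC(C)(C)[Si](C)(C)OC[C@H](C)/C=C/[C@H](C)[C@@](C)(O)[C@H]1OC(C)(C)O[C@@]1(C)CO | intermediate
17 | bis(triethylsilyl) ether of 16 | CC(C)(C)[Si](C)(C)OC[C@H](C)/C=C/[C@H](C)[C@@](C)(O[Si](CC)(CC)CC)[C@H]1OC(C)(C)O[C@@]1(C)CO[Si](CC)(CC)CC | intermediate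
18 | (4R,5S)-5-[(2R,3S,4E,6R)-7-[(tert-butyldimethylsilyl)oxy]-3,6-dimethyl-2-[(triethylsilyl)oxy]hept-4-en-2-yl]-2,2,4-trimethyl-1,3-dioxolane-4-carbaldehyde | CC(C)(C)[Si](C)(C)OC[C@H](C)/C=C/[C@H](C)[C@@](C)(O[Si](CC)(CC)CC)[C@H]1OC(C)(C)O[C@@]1(C)C=O | intermediate
19 | 1β-[(E)-3-[(tert-butyldimethylsilyl)oxy]-2-methylprop-1-en-1-yl]-4α,5α-(isopropylidenedioxy)-2β,3β,5β-trimethyl-3α-[(triethylsilyl)oxy]cyclohexan-6α-ol | CC(C)(C)[Si](C)(C)OC/C(C)=C/[C@@H]1[C@H](C)[C@@](C)(O[Si](CC)(CC)CC)[C@H]2OC(C)(C)O[C@@]2(C)[C@H]1O | intermediate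
20 | 1β-[(E)-3-hydroxy-2-methylprop-1-en-1-yl]-4α,5α-(isopropylidenedioxy)-2β,3β,5β-trimethylcyclohexane-3α,6α-diol | OC/C(C)=C/[C@@H]1[C@H](C)[C@@](C)(O)[C@H]2OC(C)(C)O[C@@]2(C)[C@H]1O | intermediate
21 | (E)-3-[3α,6α-dihydroxy-4α,5α-(isopropylidenedioxy)-2β,3β,5β-trimethylcyclohex-1β-yl]-2-methylprop-2-enal | O=C/C(C)=C/[C@@H]1[C@H](C)[C@@](C)(O)[C@H]2OC(C)(C)O[C@@]2(C)[C@H]1O | intermediate
22 | 2-[(3E)-4-[3α,6α-dihydroxy-4α,5α-(isopropylidenedioxy)-2β,3β,5β-trimethylcyclohex-1β-yl]-3-methylbuta-1,3-dien-1-yl]-1,3-dioxolane (E/Z at C3′=C4′) | O1CCOC1C=C/C(C)=C/[C@@H]2[C@H](C)[C@@](C)(O)[C@H]3OC(C)(C)O[C@@]3(C)[C@H]2O | intermediate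
23 | (2E,4E)-4-methyl-5-(3α,4α,5α,6α-tetrahydroxy-2β,3β,5β-trimethylcyclohex-1β-yl)penta-2,4-dienal | O=C/C=C/C(C)=C/[C@@H]1[C@H](C)[C@@](C)(O)[C@@H](O)[C@@](C)(O)[C@H]1O | intermediate
24 | (2E,4E)-5-(4α,6α-diacetoxy-3α,5α-dihydroxy-2β,3β,5β-trimethylcyclohex-1β-yl)-4-methylpenta-2,4-dienal | O=C/C=C/C(C)=C/[C@@H]1[C@H](C)[C@@](C)(O)[C@@H](OC(C)=O)[C@@](C)(O)[C@H]1OC(C)=O | intermediate
25 | ethyl 2-methyl-3-oxopentanoate | CCC(=O)C(C)C(=O)OCC | starting material
26 | sodium lithium dianion of ethyl 2-methyl-3-oxopentanoate (C2, C4) | [Na+].[Li+].CCOC(=O)[C-](C)C(=O)[CH-]C | intermediate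
27 | ethyl 2,4-dimethyl-3,5-dioxoheptanoate | CCC(=O)C(C)C(=O)C(C)C(=O)OCC | intermediate
28 | 6-ethyl-4-hydroxy-3,5-dimethyl-2H-pyran-2-one | CCc1oc(=O)c(C)c(O)c1C | intermediate
29 | 2-ethyl-6-methoxy-3,5-dimethyl-4H-pyran-4-one | CCc1oc(OC)c(C)c(=O)c1C | intermediate
30 | lithium dienolate of 29 (deprotonated at the ethyl CH2) | [Li+].C[CH-]c1oc(OC)c(C)c(=O)c1C | intermediate
31 | 2-(1-bromoethyl)-6-methoxy-3,5-dimethyl-4H-pyran-4-one | CC(Br)c1oc(OC)c(C)c(=O)c1C | intermediate
32 | diethyl [1-(6-methoxy-3,5-dimethyl-4-oxo-4H-pyran-2-yl)ethyl]phosphonate | CCOP(=O)(OCC)C(C)c1oc(OC)c(C)c(=O)c1C | intermediate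
33 | lithium salt of the α-carbanion of 32 | [Li+].CCOP(=O)(OCC)[C-](C)c1oc(OC)c(C)c(=O)c1C | intermediate
34 | Amaurone B | COc1oc(/C(C)=C/C=C/C(C)=C/[C@@H]2[C@H](C)[C@@](C)(O)[C@@H](OC(C)=O)[C@@](C)(O)[C@H]2OC(C)=O)c(C)c(=O)c1C | target

## Step count and least certain steps

Total: 24 steps. Longest linear sequence: 18 steps (steps 1, 2, 4 to 18 and 24); step 3 and steps 19 to 23 are side branches.

**Step 13 (key step).** The 1,2-disubstituted alkene may be too weak a nucleophile for the chelated aldehyde. Slow closure would let Lewis-acid cleavage of the dioxolane or the tertiary silyl ether compete. A stepwise path through a secondary C1′ cation could lead to chloride capture or loss of the (E) geometry, and a twist-boat could erode the C1/C6 trans selectivity. The fallback makes the same C1–C6 bond with a stronger π-nucleophile and sets out from 17: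
- Ozonolysis of 17 (O3, CH2Cl2/MeOH, −78 °C; PPh3) gives the C1 aldehyde, 2-methyl-3-(triethylsilyloxy)propanal derivative F1.
- Wittig reaction with the ylide from [2-(trimethylsilyl)ethyl]triphenylphosphonium iodide and n-BuLi gives allylsilane F2.
- Swern oxidative desilylation gives the C6 aldehyde F3.
- BF3·OEt2 in CH2Cl2 at −78 °C closes the ring by intramolecular Hosomi–Sakurai allylation through the same chair, to the trans-2-vinylcyclohexanol F4.
- HF·pyridine gives the vinyl diol F5.
- Cross-metathesis with methacrolein, using the second-generation Grubbs catalyst (H2IMes)(PCy3)Cl2Ru=CHPh, gives enal 21, where the route is rejoined.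

**Step 7.** The two faces of the butenolide differ only by a methyl group against a branched alkyl group at C3, so facial discrimination may be incomplete. A hindered, electron-poor alkene also reacts slowly, which could allow over-oxidation at the alkyne. The fallback replaces substrate control by reagent control and a stereospecific opening, and sets out from 10:
- Wittig reaction with Ph3P=C(Me)CO2Et gives the (E)-hydroxy enoate F6.
- i-Bu2AlH reduces it to the (E)-allylic diol F7.
- Sharpless epoxidation with Ti(OiPr)4, D-(−)-diethyl tartrate and t-BuOOH gives the (2R,3R)-epoxy diol F8.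
- Dilute aqueous HClO4 in THF opens the oxirane with water at its tertiary carbon (C5) with inversion, to tetraol F9.
- Ag2CO3 on Celite in hot benzene oxidises the primary alcohol and closes the γ-lactone, giving 13.

**Step 6.** The hindered α-quaternary aldehyde may react slowly, so Z-selectivity could erode, and the free tertiary alkoxide may cause side reactions or incomplete ring closure. The fallback fixes the geometry by ring formation and sets out from 10. Steglich esterification of the tertiary hydroxyl with 2-(diethoxyphosphoryl)propanoic acid (DCC, DMAP) gives the phosphonoester aldehyde F10. Intramolecular Horner–Wadsworth–Emmons reaction (LiCl, i-Pr2NEt, MeCN) then gives butenolide 12 directly.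

**Step 24.** Equilibration to the (E)-trisubstituted alkene may be incomplete, and any alkoxide formed could trigger acetyl migration or β-elimination of the C6 acetate through the vinylogous C1–H. The fallback forms the same bond by aldol addition and dehydration, and sets out from 24 and 29. Lithium dienolate 30 (from 29 and LiN(SiMe3)2, THF, −78 °C) adds to 24 to give the β-hydroxy adduct F11 as a diastereomer mixture. Selective mesylation of the secondary dienylic hydroxyl (MsCl, Et3N, −20 °C) gives mesylate F12, and DBU eliminates it to the conjugated triene 34.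

**Step 4.** The opening may be misdirected: ionisation at the quaternary oxirane carbon, or transfer of an ethyl group in place of the alkynyl group. The fallback gives up hydroxyl direction and sets out from 6. TESCl and imidazole give the silyl ether F13. Lithium acetylide 7 with BF3·OEt2 in THF at −78 °C opens it at the secondary carbon with inversion to the tertiary alcohol F14. Swern oxidation converts the primary triethylsilyl ether directly into aldehyde 10.

## Further compounds

F1 | step 13 | (2R,3R)-3-[(4S,5S)-2,2,5-trimethyl-5-[(triethylsilyloxy)methyl]-1,3-dioxolan-4-yl]-2-methyl-3-(triethylsilyloxy)butanal (C1 aldehyde from ozonolysis of 17; configuration as in 17) | O=C[C@H](C)[C@@](C)(O[Si](CC)(CC)CC)[C@H]1OC(C)(C)O[C@@]1(C)CO[Si](CC)(CC)CC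
F2 | step 13 | allylsilane: F1 with CHO replaced by CH=CH–CH2SiMe3 (E/Z mixture) | C[Si](C)(C)CC=C[C@H](C)[C@@](C)(O[Si](CC)(CC)CC)[C@H]1OC(C)(C)O[C@@]1(C)CO[Si](CC)(CC)CC
F3 | step 13 | C6 aldehyde of F2 (dioxolane-4-carbaldehyde) | C[Si](C)(C)CC=C[C@H](C)[C@@](C)(O[Si](CC)(CC)CC)[C@H]1OC(C)(C)O[C@@]1(C)C=O
F4 | step 13 | 1β-ethenyl-4α,5α-(isopropylidenedioxy)-2β,3β,5β-trimethyl-3α-[(triethylsilyl)oxy]cyclohexan-6α-ol | C=C[C@@H]1[C@H](C)[C@@](C)(O[Si](CC)(CC)CC)[C@H]2OC(C)(C)O[C@@]2(C)[C@H]1O
F5 | step 13 | 1β-ethenyl-4α,5α-(isopropylidenedioxy)-2β,3β,5β-trimethylcyclohexane-3α,6α-diol | C=C[C@@H]1[C@H](C)[C@@](C)(O)[C@H]2OC(C)(C)O[C@@]2(C)[C@H]1O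
F6 | step 7 | ethyl (2E,4S,5S,8R)-9-[(tert-butyldimethylsilyl)oxy]-4-hydroxy-2,4,5,8-tetramethylnon-2-en-6-ynoate | CC(C)(C)[Si](C)(C)OC[C@H](C)C#C[C@H](C)[C@@](C)(O)/C=C(\C)C(=O)OCC
F7 | step 7 | (E)-allylic diol from reduction of F6 (ester to CH2OH) | CC(C)(C)[Si](C)(C)OC[C@H](C)C#C[C@H](C)[C@@](C)(O)/C=C(\C)CO
F8 | step 7 | (2R,3R)-epoxy diol from F7 (oxirane across C4–C5) | CC(C)(C)[Si](C)(C)OC[C@H](C)C#C[C@H](C)[C@@](C)(O)[C@H]1O[C@]1(C)CO
F9 | step 7 | tetraol from opening of F8 at C5 (C3, C4, C5, C6 hydroxyls) | CC(C)(C)[Si](C)(C)OC[C@H](C)C#C[C@H](C)[C@@](C)(O)[C@@H](O)[C@@](C)(O)CO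
F10 | step 6 | 2-(diethoxyphosphoryl)propanoate ester of the tertiary hydroxyl of 10 | CC(C)(C)[Si](C)(C)OC[C@H](C)C#C[C@H](C)[C@@](C)(OC(=O)C(C)P(=O)(OCC)OCC)C=O
F11 | step 24 | aldol adduct of 30 and 24 (C5′ carbinol, C6′ CHMe, diastereomer mixture) | COc1oc(C(C)C(O)/C=C/C(C)=C/[C@@H]2[C@H](C)[C@@](C)(O)[C@@H](OC(C)=O)[C@@](C)(O)[C@H]2OC(C)=O)c(C)c(=O)c1C
F12 | step 24 | C5′ methanesulfonate of F11 | COc1oc(C(C)C(OS(C)(=O)=O)/C=C/C(C)=C/[C@@H]2[C@H](C)[C@@](C)(O)[C@@H](OC(C)=O)[C@@](C)(O)[C@H]2OC(C)=O)c(C)c(=O)c1C
F13 | step 4 | triethylsilyl ether of 6 | CC[Si](CC)(CC)OC[C@]1(C)O[C@H]1C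
F14 | step 4 | 1-O-triethylsilyl ether of 9 | CC(C)(C)[Si](C)(C)OC[C@H](C)C#C[C@H](C)[C@@](C)(O)CO[Si](CC)(CC)CC
A1 | alternative 1 | cis-5-{[(tert-butyldimethylsilyl)oxy]methyl}-1,3,6-trimethylcyclohexa-1,3-diene | CC(C)(C)[Si](C)(C)OC[C@@H]1[C@H](C)C(C)=CC(C)=C1
A2 | alternative 1 | 2,3-dioxabicyclo[2.2.2]oct-5-ene endoperoxide from A1 | CC(C)(C)[Si](C)(C)OC[C@@H]1[C@H](C)[C@@]2(C)OO[C@@H]1C(C)=C2
A3 | alternative 2 | 5-(menthyloxy)furan-2(5H)-one | O=C1O[C@@H](O[C@@H]2C[C@H](C)CC[C@H]2C(C)C)C=C1
A4 | alternative 2 | (1E,3Z)-1-methoxy-2-methyl-3-(trimethylsilyloxy)penta-1,3-diene | CO/C=C(C)/C(O[Si](C)(C)C)=C/C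
A5 | alternative 2 | cis-fused cyclohexenone lactone with the menthyloxy acetal | O=C1O[C@@H](O[C@@H]3C[C@H](C)CC[C@H]3C(C)C)[C@H]2[C@@H]1C=C(C)C(=O)[C@H]2C
A6 | alternative 3 | 1β-{[(tert-butyldimethylsilyl)oxy]methyl}-2β,3β,5-trimethylcyclohex-4-ene-3α,6α-diol | CC(C)(C)[Si](C)(C)OC[C@@H]1[C@H](C)[C@@](C)(O)C=C(C)[C@H]1O
A7 | alternative 3 | all-cis 1β-{[(tert-butyldimethylsilyl)oxy]methyl}-2β,3β,5β-trimethylcyclohexane-3α,4α,5α,6α-tetraol | CC(C)(C)[Si](C)(C)OC[C@@H]1[C@H](C)[C@@](C)(O)[C@@H](O)[C@@](C)(O)[C@H]1O
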